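The easy mistake with this flask was to scale its product rate down with its smaller charge of solid reagent.

| setting | midnight | autumn | flask |
|---|---|---|---|
| left-handed substrate | 0.053 M | 0.053 M | 0.053 M |
| right-handed substrate | 0.053 M | 0.053 M | 0.053 M |
| solid reagent | 4.2 equiv | 6.6 equiv | 3.00 equiv |
| remark | run made earlier | run made earlier |  |
| time |  |  | 30 h |

| run | time / h | left-handed product / % | left-handed substrate / % |
|---|---|---|---|
| midnight | 3.00 | 0 | 49.4 |
| midnight | 4.00 | 0 | 48.4 |
| midnight | 6.00 | 0.5 | 47.3 |
| midnight | 10.0 | 1.1 | 46.8 |
| midnight | 15.0 | 2.4 | 45.5 |
| midnight | 25.0 | 5.0 | 45.4 |
| midnight | 40.0 | 9.8 | 41.3 |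
| autumn | 5.00 | 0.8 | 48.3 |
| autumn | 10.0 | 0.6 | 47.6 |
| autumn | 15.0 | 3.6 | 47.1 |
| autumn | 20.0 | 3.7 | 46.3 |
| autumn | 25.0 | 6.1 | 43.7 |
| autumn | 30.0 | 8.1 | 44.1 |
| autumn | 40.0 | 10.2 | 40.1 |

(readings scatter by 1 percentage point)

- coupling partner is single-handed; left-handed substrate and right-handed substrate are mirror images of each other, charged as a racemate, each of them at the stated concentration
- as a solid, counted per litre of solution: solid reagent
- the analysis behind the earlier runs scatters by 1 percentage point, standard deviation
- at the start none of the solid reagent is in solution
- coupling partner is what solid reagent becomes in solution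
- the handed part of coupling partner does not stay in what it makes, so the products of the two hands are mirror images too

- oak: doubling the dissolution coefficient of the solid reagent, all else as stated
- ash: doubling the solubility of the solid reagent, all else as stated

- how much left-handed product there is at 30 h, in percent of the left-handed substrate and right-handed substrate together charged
- concentration of coupling partner in solution at 15 h, in percent of saturation
- the change that raises the amount of left-handed product at 30 h, in percent of the left-handed substrate and right-handed substrate together charged most ("none" if none brings more than 2 percentage points) (oak / ash / none)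
- amount of left-handed product at 30 h, in percent of the left-handed substrate and right-handed substrate together charged, after ash

The autumn run held 1.57 times the solid of the midnight run, yet at 40.0 h the two read 9.8% and 10.2% of left-handed product, a gap of 0.4 percentage points against a scatter of 1 point. So I pooled them as one curve and carried it to this flask, though its 3.00 equiv lay outside the charges tried.

Then I followed the rate, as a fraction of the whole charge per hour. At the start none of the solid reagent was in solution, and the midnight run read 0% at 4.00 h. Between 25.0 h and 40.0 h the pooled readings gave 0.00297 h⁻¹, my late rate, the fraction of the charge turned into left-handed product per hour once the lag is over. Stretch by stretch, the pooled readings gave: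

| stretch | pooled rate | share of late rate |
|---|---|---|
| start to 15 h | 0.00200 h⁻¹ | 0.673 |
| 15 h to 25.0 h | 0.00255 h⁻¹ | 0.859 |

Both stretches read slower than the late rate, and together they amount to a lag (an induction period) of 6.29 h, where the late line, run back from the pooled reading at 25.0 h, meets zero. The late rate times the hours past the lag gave me 7.03% at 30 h.

The forecast stood lower, at 5.9% (4.9% to 7%), with 68% of saturation at 15 h, ash as the best change and 11% after it, on the ground that “the product rate follows its concentration”.

The flask gave 7.08%, 18.6% of saturation at 15 h, ash as the best change with a gain of 6.5 points (oak 4.8 points), and 13.6% after ash.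

    solid reagent ⇌ coupling partner, rate k1*(cs1 - [coupling partner]) while solid is left; crystals form when [coupling partner] > cs1 (solubility = 21.0 mM, k = 0.0300 h⁻¹)
    coupling partner + left-handed substrate → left-handed product (k = 1.50 L mol⁻¹ h⁻¹)
    achiral form → waste (k = 0.0450 h⁻¹)
    left-handed substrate ⇌ achiral form (K = 0.0350, k = 0.190 h⁻¹)
    right-handed substrate ⇌ achiral form (K = 0.0350, k = 0.190 h⁻¹)
    coupling partner + right-handed substrate → right-handed product (k = 0.580 L mol⁻¹ h⁻¹)
    coupling partner ⇌ dormant form (K = 0.700, k = 0.00870 h⁻¹)

At 30.0 h in this flask coupling partner was made 1.06 times as fast as it was used up, each step net (a quasi-steady state). Its half-life in this flask by the path to left-handed product alone, with the other concentrations as charged, is 8.7 h, shorter than 30 h. Read at 5.0 d, the same flask comes to 33.8% of left-handed product by late rate and lag; computed, it holds 31.8%.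

(The readings are simulated with constants of no real substance.)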